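The easy step is a subtraction: in every recipe below, the substrates together make 0.700 M, more than the 0.100 M of partner. So partner is the limiting reagent, and once the protic impurity has taken its 2.00 mM, 0.0980 M remains to be shared out.

common to all: second substrate 0.500 M; third substrate 0.100 M; protic impurity 2.00 mM; time 5.0 d
- violet: starting material 0.10 M; partner 0.100 M; everything together at the start at 20 °C, warmed to 50 °C at 25 h
- ochre: starting material 0.10 M; partner 0.100 M (fed, over 25 h); the addition at 20 °C, then warmed to 50 °C; the feed brings no volume worth counting
- grey: starting material 0.10 M (fed, over 25 h); partner 0.100 M; all else is in the flask from the start; the feed brings no volume worth counting; temperature 50 °C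
- red: starting material 0.10 M; partner 0.100 M (fed, over 25 h); all else is in the flask from the start; the feed brings no volume worth counting; temperature 50 °C
- teal: starting material 0.10 M; partner 0.100 M (in portions, 5, over 25 h); first portion at the start, last at 25 h; temperature 50 °C

    starting material + partner → target (k1 = 0.536 M⁻¹ h⁻¹, Ea1 = 60.0 kJ mol⁻¹)
    second substrate + partner → second product (k2 = 0.271 M⁻¹ h⁻¹, Ea2 = 85.0 kJ mol⁻¹)
    third substrate + partner → third product (k3 = 0.257 M⁻¹ h⁻¹, Ea3 = 81.0 kJ mol⁻¹)
    partner + protic impurity → quenched reagent (k4 = 75.7 M⁻¹ h⁻¹, Ea4 = 71.0 kJ mol⁻¹)
    (constants at 50 °C)

- the constants hold at 50 °C; other temperatures follow from the activation energies

1. which flask leads in amount of target, in percent of the starting material charged ("all alike" within 1.5 percentage points) (violet / ochre / grey / red / teal / all alike)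
2. how much target is there at the end, in percent of the starting material charged: violet
3. how much target is there at the end, in percent of the starting material charged: ochre
4. how much target is there at the end, in percent of the starting material charged: grey
5. how much target is there at the end, in percent of the starting material charged: red
6. how much target is there at the end, in percent of the starting material charged: teal

Each step uses partner to the same power, so at one temperature partner divides among the substrates as their constants times their concentrations, however it is dosed. I call target's share that product for starting material over the sum of the products for the three substrates. For red and teal at 50 °C the charges give 25.0%, hence 24.5% of target. But starting material falls by that much while second and third substrates fall by about 12.3%, a faster fall, so I replace each curve by its mean between start and end. This gives the mean share of target, 23.7%, and so 23.2% of target in red and in teal alike.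

At 20 °C the share at the start is 45.6%, higher than at 50 °C, because the target step has the lowest activation energy. Violet starts its cold hours with its whole partner charge and ochre with none, so I put violet first and ochre second. In grey, partner lasts about 6.20 h among the second and third substrates, shorter than the 25 h feed of starting material, so I expect grey far lower, without a number.

The forecast names violet and gives 27.4% for violet, 25.5% for ochre, 7.3% for grey, 23.3% for red and 23.3% for teal, saying of the partner exposure “which makes red and teal identical whatever the dosing”.

The simulation gives 27.4% for violet, 25.4% for ochre, 7.22% for grey, 23.3% for red and 23.3% for teal, so violet leads, and the target I reckoned from my mean share stands at 23.2% against the 23.3% of red.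

In violet, the second substrate's use of partner over the target step's is 0.98 at the start and 2.9 at 1.15 d, higher once the flask is warm. Violet ends 4.1 percentage points above red, which has no cold hours.

Now take the neighbour of violet charged with 0.40 M of starting material. Scaling the odds of the mean share by that charge gives a share of 55.4%, so 13.6% of its own charge with the cold hours not counted. The computed neighbour gives 16.0%, higher, as violet stands above red.

Its constants are those of an exercise; what happens was integrated by code.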